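The vessel was closed, stirred and isothermal, and the noon flask in it had been followed for only 6.00 min.

| setting | noon | summer | flask |
|---|---|---|---|
| starting material | 0.095 M | 0.19 M | 0.095 M |
| precatalyst | 0.95 mM | 0.95 mM | 0.95 mM |
| remark | the very flask that is asked about, followed so far | run made earlier |  |
| time |  |  | 80 min |

| run | time / min | product / % | starting material / % |
|---|---|---|---|
| noon | 1.50 | 1.0 | 98.9 |
| noon | 3.00 | 0.3 | 101.2 |
| noon | 5.00 | 0.5 | 98.1 |
| noon | 6.00 | 0 | 98.9 |
| summer | 6.00 | 1.6 | 100.2 |
| summer | 15.0 | 0.6 | 99.2 |
| summer | 30.0 | 2.7 | 94.7 |
| summer | 80.0 | 24.8 | 77.0 |

(each reading ± 1 percentage point)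

- at 80 min, what has stopped the reaction, if anything has (no working catalyst is left / all of the starting material has reacted / it is still moving / forward and back rates have come level)
- product at 80 min, in percent of the starting material charged

The noon readings showed no product beyond the scatter of 1 percentage point, so I reckoned from the summer flask, which held the same precatalyst on twice the starting material. By 80.0 min the summer flask had made 49.6 turnovers; this turnover number, moles of product per mole of precatalyst charged, was what I carried.

I solved both ends. If the amount of starting material made no difference to the rate, the noon flask would repeat that number, and with 100 starting material per precatalyst it would reach 49.6% of its charge. If the rate were first order in starting material, the fraction would repeat instead, at 24.8%. I joined them at the middle, 37.2%, with the flask still moving.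

The forecast read it is still moving and 30%, within 14% to 52%, with “no sign of equilibrium or catalyst death”.

The flask gave it is still moving and 43.6% product at 80 min.

    starting material + free catalyst → catalyst intermediate A (k = 2.30 L mol⁻¹ s⁻¹)
    catalyst intermediate A → catalyst intermediate B (k = 0.0290 s⁻¹)
    catalyst intermediate B → free catalyst + product (k = 1.40 s⁻¹)
    precatalyst ⇌ free catalyst (K = 2.20, k = 2.20 × 10⁻⁴ s⁻¹)

That is 43.6 turnovers, 0.880 of the summer number and nearer the first end. The same number on a neighbour flask with 0.600 of the precatalyst charge gave 26.2%, and that flask simulated 26.7%. The asked flask had not come to rest: its product went from 13.2% at 40.0 min to 43.6% at 80.0 min, a rise of 30 points over the second half of the time. Left until 800 min, ten times the asked time, it stood at 100% product and 0% starting material, with 68.8% of the catalyst charged as free catalyst and 31.2% as precatalyst.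

(Readings and results stem from a simulated flask with made-up constants; scatter was added.)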